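The target is a labdane. Its trans-decalin (rings A/B: C5, C8 carbinol, C9, C10) plus C11, the CH2 on C9, is the skeleton of cheap (+)-sclareolide minus the lactone carbonyl carbon. The route rests on the C11–C12 disconnection (C12 = next side-chain CH2): the saponified lactone, a γ-hydroxy carboxylate, is oxidised under Ir/Ni metallaphotoredox catalysis, loses its carboxyl carbon as CO2, and the C11 radical is joined to C12 of an (R)-configured C5 bromide that already carries the 3-phenylpropanoate. One operation thus cleaves the former lactone-ring C–C bond, forms the new C11–C12 bond and gives the target; the ring stereocentres come from sclareolide, C13 from (R)-β-methyl-γ-butyrolactone.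

Key step: step 5

Remark: labdane numbering is used (C8 = carbinol carbon, C9 = ring CH bearing the side chain, C11 and C12 = first and second side-chain CH2, C13 = CH(CH3), C15 = OCH2); (R)-β-methyl-γ-butyrolactone is assumed to be purchasable as a single enantiomer.

Step 1
Reactants: 1 (+)-sclareolide
Product: 2 potassium 2-[(1R,2R,4aS,8aS)-2-hydroxy-2,5,5,8a-tetramethyldecahydronaphthalen-1-yl]acetate
Conditions: KOH (1.00 equiv, 1 in 5 mol% excess), MeOH/H2O, reflux; evaporate, dry azeotropically with toluene
Reagents that add atoms: potassium hydroxide, [K+].[OH-]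
Why: Saponification of the γ-lactone by acyl–oxygen cleavage is irreversible once the carboxylate forms, leaves the C8–O bond and all four stereocentres untouched, and a slight deficit of hydroxide ensures that no free base is carried into step 5.

Step 2
Reactants: 3 (R)-4-methyldihydrofuran-2(3H)-one
Product: 5 methyl (R)-4-bromo-3-methylbutanoate, via bromo acid 4 (not isolated)
Conditions: HBr (33% in AcOH), 70 °C; then MeOH, rt
Reagents that add atoms: hydrogen bromide, Br; methanol, CO
Why: Bromide opens the protonated lactone at the O–CH2 carbon (SN2, alkyl–oxygen cleavage) and the liberated acid is trapped in the same pot by Fischer esterification, so the stereocentre, one carbon away from both reacting sites, is not involved.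

Step 3
Reactants: 5 methyl (R)-4-bromo-3-methylbutanoate
Product: 6 (R)-4-bromo-3-methylbutan-1-ol
Conditions: DIBAL-H (2.2 equiv), CH2Cl2, −78 → 0 °C; cold Rochelle-salt work-up
Reagents that add atoms: none
Why: DIBAL-H reduction of the ester to the primary alcohol should proceed without touching the primary C–Br bond, and the cold, non-basic work-up should keep the bromo alcohol from closing to the tetrahydrofuran.

Step 4
Reactants: 6 (R)-4-bromo-3-methylbutan-1-ol; 7 3-phenylpropanoyl chloride
Product: 8 (R)-4-bromo-3-methylbutyl 3-phenylpropanoate
Conditions: pyridine, CH2Cl2, 0 °C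
Reagents that add atoms: none
Why: Nucleophilic acyl substitution of the acid chloride by the primary alcohol should be fast at 0 °C, and pyridine is too weak a base to trigger intramolecular ether formation.

Step 5
Reactants: 2 potassium 2-[(1R,2R,4aS,8aS)-2-hydroxy-2,5,5,8a-tetramethyldecahydronaphthalen-1-yl]acetate (1.5 equiv); 8 (R)-4-bromo-3-methylbutyl 3-phenylpropanoate
Product: 9 (3S)-5-[(1R,2R,4aS,8aS)-2-hydroxy-2,5,5,8a-tetramethyldecahydronaphthalen-1-yl]-3-methylpentyl 3-phenylpropanoate
Conditions: Ir[dF(CF3)ppy]2(dtbbpy)PF6 (2 mol%), NiCl2·glyme (10 mol%), 4,4′-(MeO)2-bpy (10 mol%), degassed MeCN/H2O, blue LEDs (450 nm), rt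
Reagents that add atoms: none
Why: Visible-light-excited Ir(III) oxidises the carboxylate of 2 by single-electron transfer, loss of CO2 gives the primary C11 radical, a bipyridine-ligated nickel centre combines this radical with the alkyl group delivered by oxidative addition of the C12–Br bond of 8, and reductive elimination from the dialkylnickel(III) species forms the C11–C12 bond while Ir(II) returns nickel to its low-valent state. The closest known reaction type is the nickel/photoredox decarboxylative C(sp3)–C(sp3) cross-coupling of aliphatic carboxylic acids with alkyl bromides. No ring is closed. No stereocentre is formed: C9 beside the radical carbon and C13 beside the C–Br carbon are spectators, so the four ring centres of 1 and the centre of 3 should pass unchanged into 9. The step needs cross- over homo-coupling, which the two different activation modes (oxidation of the carboxylate, oxidative addition of the bromide) secure, and it needs radical capture to outrun SN2 O-alkylation of the carboxylate by 8 and β-hydride elimination at nickel, which the β-branch beside C12–Br and the bidentate bipyridine ligand disfavour. The carboxylate form keeps the γ-hydroxy acid from relactonising, and the free tertiary C8–OH and the ester of 8 should be inert under these near-neutral, room-temperature conditions.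

Compound list
1 | (+)-sclareolide, (3aR,5aS,9aS,9bR)-3a,6,6,9a-tetramethyldecahydronaphtho[2,1-b]furan-2(1H)-one | O=C1C[C@@H]2[C@@]3(C)CCCC(C)(C)[C@@H]3CC[C@@]2(C)O1 | starting material
2 | potassium 2-[(1R,2R,4aS,8aS)-2-hydroxy-2,5,5,8a-tetramethyldecahydronaphthalen-1-yl]acetate | [K+].[O-]C(=O)C[C@@H]1[C@@]2(C)CCCC(C)(C)[C@@H]2CC[C@@]1(C)O | intermediate
3 | (R)-4-methyldihydrofuran-2(3H)-one ((R)-β-methyl-γ-butyrolactone) | C[C@@H]1CC(=O)OC1 | starting material
4 | (R)-4-bromo-3-methylbutanoic acid (bromo acid, not isolated) | C[C@H](CC(=O)O)CBr | intermediate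
5 | methyl (R)-4-bromo-3-methylbutanoate | C[C@H](CC(=O)OC)CBr | intermediate
6 | (R)-4-bromo-3-methylbutan-1-ol | C[C@H](CCO)CBr | intermediate
7 | 3-phenylpropanoyl chloride | O=C(Cl)CCc1ccccc1 | starting material
8 | (R)-4-bromo-3-methylbutyl 3-phenylpropanoate | C[C@H](CCOC(=O)CCc1ccccc1)CBr | intermediate
9 | (3S)-5-[(1R,2R,4aS,8aS)-2-hydroxy-2,5,5,8a-tetramethyldecahydronaphthalen-1-yl]-3-methylpentyl 3-phenylpropanoate ((13S)-8α-hydroxylabdan-15-yl 3-phenylpropanoate) | C[C@H](CCOC(=O)CCc1ccccc1)CC[C@@H]1[C@@]2(C)CCCC(C)(C)[C@@H]2CC[C@@]1(C)O | target

Total step count: 5. Longest linear sequence: 4 steps (3 → 5 → 6 → 8 → 9).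

Steps most likely to fail

1. Step 5. Single-electron oxidation of the unstabilised primary carboxylate may be too slow to compete with catalyst decay. The carboxylate may instead be O-alkylated by the bromide, or the alkylnickel intermediates may be lost by β-hydride elimination or protodehalogenation. The fallback sets out from 1 and forms the same C11–C12 bond by a two-electron-precursor cross-coupling. DIBAL-H (CH2Cl2, −78 °C) should reduce 1 to the lactol F1. PhI(OAc)2/I2 under visible light should then generate the anomeric alkoxy radical, whose β-fragmentation cleaves the C11–C12 bond and gives the iodo formate F2, with the old C12 left on the C8 oxygen as a formate. Bromide 8 is converted with zinc dust (cat. I2, DMA, 70 °C) into the alkylzinc bromide F3. A Ni(cod)2/s-Bu-Pybox Negishi alkyl–alkyl coupling of F2 with F3 (DMA, rt) should give the formate ester F4. KHCO3 in MeOH (0 °C → rt) should remove the formate much faster than the primary 3-phenylpropanoate is attacked, returning to the route at 9.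

2. Step 3. The aluminium alkoxide or the free bromo alcohol may displace its own bromide during reduction, work-up or concentration, closing to volatile 3-methyltetrahydrofuran; material may also be lost by evaporation. The fallback sets out from 5 and postpones the reduction until no halide is left. Ester 5 is coupled with 2 under the conditions of step 5 to give the hydroxy methyl ester F5. LiAlH4 (THF, 0 °C) should reduce it to the diol F6. Acylation with 7 (pyridine, CH2Cl2, 0 °C) should take place only at the primary C15–OH, the tertiary C8–OH being unreactive, and returns to the route at 9.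

3. Step 2. Attack of bromide at the β-branched O–CH2 carbon is slow, and the bromo acid may reclose to the lactone before it is esterified, so the opening may stall at an equilibrium mixture. The fallback sets out from 3 and bypasses 5 and 6. LiAlH4 (THF, 0 °C) should give (R)-2-methylbutane-1,4-diol F7. An Appel reaction (CBr4, PPh3, CH2Cl2) should give (R)-1,4-dibromo-2-methylbutane F8. One equivalent of caesium 3-phenylpropanoate F9 (from 3-phenylpropanoic acid and Cs2CO3 in DMF, rt) should substitute the unbranched CH2Br far faster than the β-branched one (SN2 rate difference), returning to the route at 8. Its weak point is the removal of the minor regioisomer, which would require careful chromatography.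

Further compounds
F1 | step 5 | (3aR,5aS,9aS,9bR)-3a,6,6,9a-tetramethyldodecahydronaphtho[2,1-b]furan-2-ol (sclareolide lactol, anomer mixture) | OC1C[C@@H]2[C@@]3(C)CCCC(C)(C)[C@@H]3CC[C@@]2(C)O1
F2 | step 5 | (1R,2R,4aS,8aS)-1-(iodomethyl)-2,5,5,8a-tetramethyldecahydronaphthalen-2-yl formate | IC[C@@H]1[C@@]2(C)CCCC(C)(C)[C@@H]2CC[C@@]1(C)OC=O
F3 | step 5 | [(2R)-2-methyl-4-(3-phenylpropanoyloxy)butyl]zinc bromide | C[C@H](CCOC(=O)CCc1ccccc1)C[Zn]Br
F4 | step 5 | (3S)-5-[(1R,2R,4aS,8aS)-2-(formyloxy)-2,5,5,8a-tetramethyldecahydronaphthalen-1-yl]-3-methylpentyl 3-phenylpropanoate | C[C@H](CCOC(=O)CCc1ccccc1)CC[C@@H]1[C@@]2(C)CCCC(C)(C)[C@@H]2CC[C@@]1(C)OC=O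
F5 | step 3 | methyl (3S)-5-[(1R,2R,4aS,8aS)-2-hydroxy-2,5,5,8a-tetramethyldecahydronaphthalen-1-yl]-3-methylpentanoate | C[C@H](CC(=O)OC)CC[C@@H]1[C@@]2(C)CCCC(C)(C)[C@@H]2CC[C@@]1(C)O
F6 | step 3 | (1R,2R,4aS,8aS)-1-[(3S)-5-hydroxy-3-methylpentyl]-2,5,5,8a-tetramethyldecahydronaphthalen-2-ol | C[C@H](CCO)CC[C@@H]1[C@@]2(C)CCCC(C)(C)[C@@H]2CC[C@@]1(C)O
F7 | step 2 | (R)-2-methylbutane-1,4-diol | C[C@H](CCO)CO
F8 | step 2 | (R)-1,4-dibromo-2-methylbutane | C[C@H](CCBr)CBr
F9 | step 2 | caesium 3-phenylpropanoate | [Cs+].[O-]C(=O)CCc1ccccc1
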